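**Retrosynthetic overview**
1. The C7–O prenyl ether is cut last (Williamson), leaving 7-hydroxy-3',4'-dimethoxyisoflavone (cladrin) and prenyl bromide.
2. The C2=C3 double bond is taken back to the racemic isoflavanone (dehydrogenation), so C3 becomes an sp3 α-keto carbon.
3. Key disconnection C3–C1': the α-carbon of 7-hydroxychroman-4-one is used as an electrophile (enolonium, a trivalent-iodine enolate made from its silyl enol ether) and veratrole as the nucleophile. This is a direct C–H/C–H union of two natively nucleophilic carbons, with regiochemistry set by para attack on veratrole.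
4. No ring is formed in the route: rings A and C are bought together as 7-hydroxychroman-4-one and ring B as veratrole; ring B is attached before ring C is dehydrogenated to the pyranone.

Assumption: the target has no stereocentre and no stereogenic double bond, so no enantiocontrol is needed; the one stereocentre that appears on the way (C3 of 6) is racemic and is removed in step 3.

**Route**

Step 1
Reactants: 1 7-hydroxychroman-4-one
Product: 2 4,7-bis(trimethylsilyloxy)-2H-chromene
Conditions: TMSOTf (2.4 equiv), Et3N (3 equiv), CH2Cl2, 0 °C to rt; concentrate, triturate with pentane, filter (no aqueous work-up)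
Reagents that add atoms: trimethylsilyl trifluoromethanesulfonate, C[Si](C)(C)OS(=O)(=O)C(F)(F)F
Why: Silyl enol ether formation by soft enolisation (the ketone has only one enolisable position, C3) with concurrent O-silylation of the phenol, so no free OH reaches the oxidant in step 2; no stereocentre is formed.

Step 2
Reactants: 2 4,7-bis(trimethylsilyloxy)-2H-chromene; 3 veratrole (1,2-dimethoxybenzene)
Product: 6 racemic 7-hydroxy-3-(3,4-dimethoxyphenyl)chroman-4-one, via trivalent-iodine enolate 4 (not isolated), via silylated isoflavanone 5 (not isolated)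
Conditions: PhI(OH)OTs (1.1 equiv), BF3·OEt2 (1.5 equiv, activator), CH2Cl2, −78 °C, add 2, 10 min; then 3 (8 equiv), −78 to −30 °C; then 1 M HCl, THF, rt
Reagents that add atoms: none
Why: Proposed new method: the silyl enol ether attacks the BF3-activated PhI(OH)OTs to give the trivalent-iodine enolate 4, whose C3 is electrophilic (an enolonium), and veratrole, added in excess only after the oxidant is consumed, attacks C3 in a Friedel–Crafts sense through its 4-position (para to one OMe) with loss of PhI, joining two carbons that are both natively nucleophilic; the closest known reaction type is the α-arylation and α-allylation of preformed ketone enolonium species with indoles, pyrroles and allylsilanes, the new C3 stereocentre is formed racemic (and is erased in step 3), and the acidic work-up cleaves the aryl silyl ether.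

Step 3
Reactants: 6 racemic 7-hydroxy-3-(3,4-dimethoxyphenyl)chroman-4-one
Product: 7 7-hydroxy-3-(3,4-dimethoxyphenyl)-4H-chromen-4-one (cladrin)
Conditions: DDQ (1.3 equiv), 1,4-dioxane, 100 °C
Reagents that add atoms: none
Why: DDQ dehydrogenation of an isoflavanone (the α-aryl ketone enolises easily and loses hydride from C2) gives the fully conjugated chromone and removes the racemic C3 centre.

Step 4
Reactants: 7 7-hydroxy-3-(3,4-dimethoxyphenyl)-4H-chromen-4-one; 8 prenyl bromide (1-bromo-3-methylbut-2-ene)
Product: 9 7-prenyloxy-3',4'-dimethoxyisoflavone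
Conditions: K2CO3 (1.5 equiv), acetone, reflux
Reagents that add atoms: none
Why: Williamson ether synthesis, in which the only acidic OH (the 7-phenol, conjugated to the C4 carbonyl) is deprotonated and O-alkylated by SN2 at the primary allylic bromide.

**Compound list**
1 | 7-hydroxychroman-4-one | O=C1CCOc2cc(O)ccc12 | starting material
2 | 4,7-bis(trimethylsilyloxy)-2H-chromene | C[Si](C)(C)OC1=CCOc2cc(O[Si](C)(C)C)ccc12 | intermediate
3 | veratrole (1,2-dimethoxybenzene) | COc1ccccc1OC | starting material
4 | enolonium species: phenyl(tosyloxy)iodo enolate of 7-(trimethylsilyloxy)chroman-4-one, drawn O-bound, BF3 not shown | Cc1ccc(cc1)S(=O)(=O)O[I](c1ccccc1)OC1=CCOc2cc(O[Si](C)(C)C)ccc12 | intermediate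
5 | racemic 3-(3,4-dimethoxyphenyl)-7-(trimethylsilyloxy)chroman-4-one | COc1ccc(cc1OC)C1COc2cc(O[Si](C)(C)C)ccc2C1=O | intermediate
6 | racemic 7-hydroxy-3-(3,4-dimethoxyphenyl)chroman-4-one | COc1ccc(cc1OC)C1COc2cc(O)ccc2C1=O | intermediate
7 | 7-hydroxy-3-(3,4-dimethoxyphenyl)-4H-chromen-4-one (cladrin) | COc1ccc(cc1OC)-c1coc2cc(O)ccc2c1=O | intermediate
8 | prenyl bromide (1-bromo-3-methylbut-2-ene) | CC(C)=CCBr | starting material
9 | 7-prenyloxy-3',4'-dimethoxyisoflavone (achiral) | COc1ccc(-c2coc3cc(OCC=C(C)C)ccc3c2=O)cc1OC | target

**Step count**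
Total steps: 4. Longest linear sequence: 4 steps (1 → 2 → 6 → 7 → 9).

**Steps most likely to fail, with fallbacks**

Step 2 (highest risk). Veratrole is only about as nucleophilic as anisole, so tosylate transfer to C3 or loss of H-2 from 4 (giving the 7-silyloxychromone) may win. The fallback moves the reversed polarity from the enolate carbon to the aryl carbon; it sets out from 3 and 2 and comes back to the route at 5. Veratrole 3 is treated with MesI(OAc)2 and TfOH in CH2Cl2 at 0 °C, which gives (3,4-dimethoxyphenyl)(mesityl)iodonium triflate F1 by substitution para to one methoxy group. This aryl-cation equivalent arylates silyl enol ether 2 under Cu(OTf)2 catalysis (10 mol %, CH2Cl2, rt), with mesityl as the non-transferred group, to give 5. The same HCl work-up then converts 5 into 6. The closest known reaction type is the copper-catalysed α-arylation of enol silanes with diaryliodonium salts.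

Step 3. DDQ may attack the electron-rich veratryl ring or the phenol, or the reaction may stall. The fallback replaces hydride abstraction by a polar α-functionalisation and elimination; it sets out from 6 and comes back at 7. Compound 6 is doubly deprotonated with LiN(iPr)2 (2.2 equiv, THF, −78 °C) and the C3 enolate is trapped with PhSeCl to give 7-hydroxy-3-(3,4-dimethoxyphenyl)-3-(phenylselanyl)chroman-4-one F2. Oxidation with H2O2 (CH2Cl2, pyridine, 0 °C) gives the selenoxide, 7-hydroxy-3-(3,4-dimethoxyphenyl)-3-(phenylseleninyl)chroman-4-one F3. F3 undergoes syn-elimination towards C2–H, the only β-hydrogens, and gives 7.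

Step 1. The aryl O–SiMe3 bond of 2 is moisture-labile, and any free phenol would be oxidised in step 2. The fallback changes the order so that no phenol protecting group is needed; it sets out from 1 and 8 and comes back at 9.
- Compound 1 is O-alkylated with 8 (K2CO3, acetone, reflux) to give 7-(3-methylbut-2-enyloxy)chroman-4-one F4.
- TMSOTf and Et3N (CH2Cl2, 0 °C) convert F4 into 7-(3-methylbut-2-enyloxy)-4-(trimethylsilyloxy)-2H-chromene F5.
- F5 is taken through the step 2 protocol (PhI(OH)OTs, BF3·OEt2, CH2Cl2, −78 °C, then 3) via the phenyl(tosyloxy)iodo enolate of 7-(3-methylbut-2-enyloxy)chroman-4-one F6 to racemic 3-(3,4-dimethoxyphenyl)-7-(3-methylbut-2-enyloxy)chroman-4-one F7.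
- F7 is dehydrogenated with IBX in DMSO at 70 °C to give 9 directly. DDQ is avoided here because it cleaves prenyl ethers.
- The price of this order is a trisubstituted alkene present during the enolonium step.

**Further compounds**
F1 | step 2 | (3,4-dimethoxyphenyl)(mesityl)iodonium triflate | COc1ccc(cc1OC)[I+]c1c(C)cc(C)cc1C.[O-]S(=O)(=O)C(F)(F)F
F2 | step 3 | racemic 7-hydroxy-3-(3,4-dimethoxyphenyl)-3-(phenylselanyl)chroman-4-one | COc1ccc(cc1OC)C1([Se]c2ccccc2)COc2cc(O)ccc2C1=O
F3 | step 3 | 7-hydroxy-3-(3,4-dimethoxyphenyl)-3-(phenylseleninyl)chroman-4-one (selenoxide, diastereomer mixture) | COc1ccc(cc1OC)C1([Se](=O)c2ccccc2)COc2cc(O)ccc2C1=O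
F4 | step 1 | 7-(3-methylbut-2-enyloxy)chroman-4-one | CC(C)=CCOc1ccc2C(=O)CCOc2c1
F5 | step 1 | 7-(3-methylbut-2-enyloxy)-4-(trimethylsilyloxy)-2H-chromene | CC(C)=CCOc1ccc2C(O[Si](C)(C)C)=CCOc2c1
F6 | step 1 | phenyl(tosyloxy)iodo enolate of 7-(3-methylbut-2-enyloxy)chroman-4-one, drawn O-bound | Cc1ccc(cc1)S(=O)(=O)O[I](c1ccccc1)OC1=CCOc2cc(OCC=C(C)C)ccc12
F7 | step 1 | racemic 3-(3,4-dimethoxyphenyl)-7-(3-methylbut-2-enyloxy)chroman-4-one | COc1ccc(cc1OC)C1COc2cc(OCC=C(C)C)ccc2C1=O
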